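The numbers in the tables were generated by integration with made-up constants; the scatter is artificial.

If the reagent left over hardly changes late in a run, the intermediate falls like a plain decay, and what matters is how long it stays in the flask compared with one clearing time.

common to all: free catalyst 2.4 mol%
- Monday's: starting material 0.12 M; reagent 1.3 equiv; second catalyst 0.2 mol%; run made earlier
- Sunday's: starting material 0.12 M; reagent 1.3 equiv; second catalyst 0.13 mol%; run made earlier
- Saturday's: starting material 0.12 M; reagent 1.3 equiv; second catalyst 0.3 mol%; run made earlier
- Friday's: starting material 0.12 M; reagent 0.65 equiv; second catalyst 0.2 mol%; run made earlier
- south-west: starting material 0.12 M (fed, over 50.0 min); reagent 1.30 equiv; second catalyst 0.2 mol%; a stirred flask in which starting material is dosed at a steady rate over 50.0 min without added volume, worked up at 100 min; time 100 min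
- south-east: starting material 0.12 M; reagent 1.30 equiv; second catalyst 0.2 mol%; everything together in a closed stirred flask, run for 100 min; time 100 min
- south: starting material 0.12 M; reagent 1.30 equiv (fed, over 50.0 min); second catalyst 0.2 mol%; a stirred flask in which reagent is dosed at a steady rate over 50.0 min without added volume, worked up at 100 min; time 100 min
- north-east: starting material 0.12 M; reagent 1.30 equiv; second catalyst 0.2 mol%; a single well-mixed tank run continuously and read at steady state, 100 min in it on average

- Monday's (time / min: intermediate / %, target / %): 25.0: 10.7, 89.6; 50.0: 3.1, 97.1; 80.0: 0.3, 99.9; 90.0: 0, 98.0
- Sunday's (time / min: intermediate / %, target / %): 6.00: 58.2, 43.0; 15.0: 30.3, 69.6; 30.0: 14.5, 85.4; 80.0: 1.8, 97.6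
- Saturday's (time / min: intermediate / %, target / %): 20.0: 8.1, 93.4; 40.0: 2.0, 98.5; 60.0: 0.5, 100.9; 80.0: 0, 99.6
- Friday's (time / min: intermediate / %, target / %): 6.00: 69.2, 31.3; 15.0: 51.0, 50.1; 30.0: 39.6, 59.4; 80.0: 35.6, 65.3

(scatter of a reading: 0.5 percentage points)

- the stated concentrations are those of everything mixed, before any reaction; amounts are the same in each set-up
- the feed brings no volume worth counting
- the earlier runs were made in a closed, stirred flask

1. the set-up with the highest amount of intermediate at the outlet or at the end, in percent of the starting material put in ("none" if the first two lie within 2 percentage points) (south-west / south-east / south / north-east / none)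
2. amount of intermediate at the outlet or at the end, in percent of the starting material put in, south-west
3. amount of intermediate at the outlet or at the end, in percent of the starting material put in, south-east
4. amount of intermediate at the outlet or at the end, in percent of the starting material put in, south
5. amount of intermediate at the outlet or at the end, in percent of the starting material put in, north-east

In Sunday's run, intermediate and target already add up to 101% at 6.00 min, so within the scatter the starting material is converted by the first reading, and I drop that step. Friday's target levels off at 65.3% on 0.65 equiv of reagent, the limiting reagent there, so reagent goes one for one into target.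

Let x be the intermediate as a fraction of the charge. With 1.3 equiv of reagent, what remains is x + S, where S = 0.300 is the surplus, and I take the rate as proportional to x(x + S). That rate makes ln((x + S)/x) climb in a straight line with time, and Monday's readings at 25.0 min and 50.0 min, on the loading of all four new flasks, give one unit of that climb in 24.2 min. This is τ, the clearing time: once x is well below S, the reagent left is nearly frozen at S, the decay is pseudo-first-order, and intermediate falls by a factor e in τ.

The other time is the stay, 100 min (in north-east on average), and their ratio is r = 4.13. For south-east, the straight line gives x = S/(1.3·e^r − 1) = 0.376%. North-east stands at steady state, where intermediate coming in as starting material balances intermediate going out and intermediate cleared: 1 − x = r·x(x + S)/S, which gives 14.1%. South-west and south have 50.0 min after dosing ends, which is 2.06 clearing times, fewer than r, so my estimate places them between those two.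

The forecast, lower than my figure for south-east, gives 1.6% for south-west, 0.35% for south-east, 1.4% for south and 14% for north-east: “The tank is clearly highest.”

The flask gives 1.45%, 0.291%, 1.25% and 13.4% in that order, with north-east highest.

    starting material + free catalyst → free catalyst + intermediate (k = 730 M⁻¹ min⁻¹)
    reagent + second catalyst + intermediate → second catalyst + target (k = 5100 M⁻² min⁻¹)

In south-east, each step taken alone at the charged amounts, the half-life of starting material, 0.33 min, is shorter than that of intermediate, 3.6 min, which is short against 100 min. At the same ratio r, south-east ends at 0.291% and north-east at 13.4%. Sunday's readings at 15.0 min and 30.0 min give a clearing time of 34.6 min, and the same line then gives 1.34% at 100 min; Sunday's charge, run that long, holds 1.40%.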